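**Retrosynthetic overview**
1. C8–O ester: target 49 ⇐ macrocyclic 8-hydroxy lactone 46 + silylated (E)-4-hydroxytiglic acid 33 (Wittig from glycolaldehyde).
2. Ten-membered ring (formed last): C9–C10 bond by intramolecular Ni-catalysed reductive coupling of the (Z)-alkenyl iodide with the C8–C9 oxirane of 44.
3. Oxirane (second, transient ring): acid 38 ⇒ chloromethyl ketone 42 (one-carbon homologation) ⇒ CBS reduction (sets C8) ⇒ ring closure.
4. γ-Lactone (first ring): C6–C7 Evans syn-aldol/lactonisation of succinate imide 25 (C11 set by Evans allylation) with enal 16.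
5. Enal 16: Cu-catalysed carbomagnesiation/iodination of propargyl alcohol (C4=C5), Pd aminocarbonylation (C6), Stork–Zhao olefination (C1=C10).

Assumption: C1–C15 are germacrane atom labels; oxazolidinone auxiliaries, PPh3, silyl chlorides and MeNH(OMe) are reagents (none of their atoms reaches the target) and are not numbered. D = (1Z,5Z)-2-{[(tert-butyldiphenylsilyl)oxy]methyl}-6-iodohepta-1,5-dien-1-yl.

**Route**

Step 1
Reactants: 1 prop-2-yn-1-ol; 2 2-(2-bromoethyl)-1,3-dioxolane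
Product: 5 (Z)-2-[2-(1,3-dioxolan-2-yl)ethyl]-3-iodoprop-2-en-1-ol, via Grignard reagent 3 (not isolated), via alkenylmagnesium chelate 4 (not isolated)
Conditions: Mg, THF, 25 °C; then 1, CuI (10 mol %), THF, −10 °C → rt, 18 h; then I2, THF, −20 °C
Reagents that add atoms: iodine, II
Why: Copper-catalysed anti-carbomagnesiation of propargyl alcohol (Duboudin type) puts the alkyl group on C4 and magnesium on C5 cis to the chelating CH2O–Mg, so iodinolysis with retention fixes the C4=C5 geometry (I, the later C6, cis to C15).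

Step 2
Reactants: 5 (Z)-2-[2-(1,3-dioxolan-2-yl)ethyl]-3-iodoprop-2-en-1-ol
Product: 6 tert-butyl{[(2Z)-2-[2-(1,3-dioxolan-2-yl)ethyl]-3-iodoprop-2-en-1-yl]oxy}diphenylsilane
Conditions: TBDPSCl, imidazole, DMF, rt
Reagents that add atoms: tert-butyl(chloro)diphenylsilane, CC(C)(C)[Si](Cl)(c1ccccc1)c1ccccc1
Why: Standard silylation of a primary allylic alcohol; TBDPS survives the later aqueous acid and HCl steps and prevents butenolide formation with the cis carbonyl installed next.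

Step 3
Reactants: 6 tert-butyl{[(2Z)-2-[2-(1,3-dioxolan-2-yl)ethyl]-3-iodoprop-2-en-1-yl]oxy}diphenylsilane; 7 carbon monoxide
Product: 8 (2Z)-3-{[(tert-butyldiphenylsilyl)oxy]methyl}-5-(1,3-dioxolan-2-yl)-N-methoxy-N-methylpent-2-enamide
Conditions: Pd(OAc)2 (5 mol %), Xantphos (6 mol %), MeNH(OMe)·HCl, Et3N, CO (1 atm), PhMe, 70 °C
Reagents that add atoms: N,O-dimethylhydroxylamine hydrochloride, CNOC.Cl
Why: Pd-catalysed aminocarbonylation (oxidative addition, CO insertion, aminolysis) converts the alkenyl iodide into the Weinreb amide, adding C6 with retention of alkene geometry.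

Step 4
Reactants: 8 (2Z)-3-{[(tert-butyldiphenylsilyl)oxy]methyl}-5-(1,3-dioxolan-2-yl)-N-methoxy-N-methylpent-2-enamide
Product: 9 (2Z)-3-{[(tert-butyldiphenylsilyl)oxy]methyl}-N-methoxy-N-methyl-6-oxohex-2-enamide
Conditions: 1 M HCl, THF, rt
Reagents that add atoms: water, O
Why: Acid-catalysed acetal hydrolysis frees the C1 aldehyde while the Weinreb amide and the TBDPS ether tolerate dilute acid.

Step 5
Reactants: 10 iodoethane
Product: 11 ethyltriphenylphosphonium iodide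
Conditions: PPh3, PhMe, reflux
Reagents that add atoms: triphenylphosphine, c1ccc(cc1)P(c1ccccc1)c1ccccc1
Why: SN2 quaternisation of triphenylphosphine gives the Wittig salt that carries C10 and C14.

Step 6
Reactants: 11 ethyltriphenylphosphonium iodide; 9 (2Z)-3-{[(tert-butyldiphenylsilyl)oxy]methyl}-N-methoxy-N-methyl-6-oxohex-2-enamide
Product: 15 (2Z,6Z)-3-{[(tert-butyldiphenylsilyl)oxy]methyl}-7-iodo-N-methoxy-N-methylocta-2,6-dienamide, via ethylidene ylide 12 (not isolated), via iodoethylphosphonium iodide 13 (not isolated), via iodo ylide 14 (not isolated)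
Conditions: n-BuLi, THF, 0 °C; I2, −78 °C; NaHMDS, −20 °C; then 9, −78 °C → rt
Reagents that add atoms: iodine, II
Why: Stork–Zhao olefination of the aliphatic aldehyde with the α-iodo ylide gives the (Z)-2-iodoalk-2-ene (I cis to C2, typically ≥10:1), while the Weinreb amide is inert at −78 °C.

Step 7
Reactants: 15 (2Z,6Z)-3-{[(tert-butyldiphenylsilyl)oxy]methyl}-7-iodo-N-methoxy-N-methylocta-2,6-dienamide
Product: 16 (2Z,6Z)-3-{[(tert-butyldiphenylsilyl)oxy]methyl}-7-iodoocta-2,6-dienal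
Conditions: DIBAL-H, THF, −78 °C; Rochelle salt work-up
Reagents that add atoms: none
Why: DIBAL-H reduction of a Weinreb amide stops at the aldehyde oxidation level, giving the enal with both alkene geometries retained.

Step 8
Reactants: 17 propanoyl chloride
Product: 18 (4R)-4-benzyl-3-propanoyl-1,3-oxazolidin-2-one
Conditions: (R)-4-benzyl-1,3-oxazolidin-2-one, Et3N, DMAP (10 mol %), CH2Cl2, 0 °C → rt
Reagents that add atoms: (4R)-4-benzyl-1,3-oxazolidin-2-one, O=C1N[C@H](Cc2ccccc2)CO1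
Why: DMAP-catalysed N-acylation installs the Evans auxiliary on the propionate unit (C11–C13).

Step 9
Reactants: 18 (4R)-4-benzyl-3-propanoyl-1,3-oxazolidin-2-one; 19 3-iodoprop-1-ene
Product: 21 (4R)-4-benzyl-3-[(2S)-2-methylpent-4-enoyl]-1,3-oxazolidin-2-one, via sodium enolate 20 (not isolated)
Conditions: NaHMDS, THF, −78 °C; then 19, −78 → −45 °C
Reagents that add atoms: none
Why: Evans asymmetric alkylation: the chelated Z-enolate is allylated on the face opposite the benzyl group, setting C11 as (S) (dr ≥ 95:5).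

Step 10
Reactants: 21 (4R)-4-benzyl-3-[(2S)-2-methylpent-4-enoyl]-1,3-oxazolidin-2-one
Product: 22 methyl (2S)-2-methylpent-4-enoate
Conditions: MeMgBr (1.2 equiv), MeOH, CH2Cl2, 0 °C
Reagents that add atoms: methanol, CO
Why: Transesterification with methoxymagnesium bromide removes the auxiliary at the exocyclic carbonyl without epimerising C11.

Step 11
Reactants: 22 methyl (2S)-2-methylpent-4-enoate
Product: 23 (3S)-4-methoxy-3-methyl-4-oxobutanoic acid
Conditions: RuCl3·xH2O (2 mol %), NaIO4, CCl4/MeCN/H2O, rt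
Reagents that add atoms: sodium periodate, [Na+].[O-][I](=O)(=O)=O; water, O
Why: Ruthenium tetroxide oxidative cleavage of the terminal alkene gives the C8 carboxylic acid (terminal CH2 lost) and leaves the C11 stereocentre untouched.

Step 12
Reactants: 23 (3S)-4-methoxy-3-methyl-4-oxobutanoic acid
Product: 25 methyl (2S)-4-[(4S)-4-benzyl-2-oxo-1,3-oxazolidin-3-yl]-2-methyl-4-oxobutanoate, via mixed pivalic anhydride 24 (not isolated)
Conditions: PivCl, Et3N, THF, −20 °C; then (S)-4-benzyl-1,3-oxazolidin-2-one, LiCl, rt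
Reagents that add atoms: (4S)-4-benzyl-1,3-oxazolidin-2-one, O=C1N[C@@H](Cc2ccccc2)CO1
Why: Mixed-anhydride N-acylation (LiCl/Et3N) occurs at the unhindered carbonyl and gives the aldol donor with the auxiliary on C8 and the ester on C12.

Step 13
Reactants: 26 methyl 2-bromopropanoate
Product: 28 methyl 2-(triphenyl-λ5-phosphanylidene)propanoate, via phosphonium bromide 27 (not isolated)
Conditions: PPh3, EtOAc, 70 °C; then 2 M NaOH, CH2Cl2, rt
Reagents that add atoms: triphenylphosphine, c1ccc(cc1)P(c1ccccc1)c1ccccc1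
Why: Quaternisation followed by deprotonation gives the stabilised Wittig ylide.

Step 14
Reactants: 28 methyl 2-(triphenyl-λ5-phosphanylidene)propanoate; 29 1,4-dioxane-2,5-diol (glycolaldehyde dimer)
Product: 31 methyl (2E)-4-hydroxy-2-methylbut-2-enoate, via glycolaldehyde monomer 30 (not isolated)
Conditions: CH2Cl2, reflux
Reagents that add atoms: none
Why: Wittig olefination of the monomeric aldehyde with a stabilised α-methyl ylide is E-selective (ester trans to CH2OH, >95:5).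

Step 15
Reactants: 31 methyl (2E)-4-hydroxy-2-methylbut-2-enoate
Product: 32 methyl (2E)-4-[(tert-butyldimethylsilyl)oxy]-2-methylbut-2-enoate
Conditions: TBSCl, imidazole, CH2Cl2, rt
Reagents that add atoms: tert-butyl(chloro)dimethylsilane, CC(C)(C)[Si](C)(C)Cl
Why: Routine silylation protects the primary allylic alcohol for the later esterification.

Step 16
Reactants: 32 methyl (2E)-4-[(tert-butyldimethylsilyl)oxy]-2-methylbut-2-enoate
Product: 33 (2E)-4-[(tert-butyldimethylsilyl)oxy]-2-methylbut-2-enoic acid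
Conditions: LiOH·H2O, THF/MeOH/H2O, rt; then 1 M HCl to pH 3
Reagents that add atoms: lithium hydroxide, [Li+].[OH-]
Why: Saponification of the methyl ester; the primary TBS ether and the E-alkene are stable to LiOH.

Step 17
Reactants: 25 methyl (2S)-4-[(4S)-4-benzyl-2-oxo-1,3-oxazolidin-3-yl]-2-methyl-4-oxobutanoate; 16 (2Z,6Z)-3-{[(tert-butyldiphenylsilyl)oxy]methyl}-7-iodoocta-2,6-dienal
Product: 36 (4S)-4-benzyl-3-{[(2R,3S,4S)-2-D-4-methyl-5-oxooxolan-3-yl]carbonyl}-1,3-oxazolidin-2-one, via boron enolate 34 (not isolated), via aldol adduct 35 (not isolated)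
Conditions: Bu2BOTf, i-Pr2NEt, CH2Cl2, −78 → 0 °C; then 16, −78 → 0 °C; pH 7 buffer, MeOH, H2O2; then PPTS (10 mol %), PhMe, 40 °C
Reagents that add atoms: none
Why: Evans syn-aldol through the Z-boron enolate and a Zimmerman–Traxler chair (benzyl group shields one face) adds 1,2 to the enal and sets C6 (R) and C7 (S), and lactonisation of the γ-hydroxy ester (tandem aldol–lactonisation) gives the trans-lactone, all-trans with the C11 methyl from step 9.

Step 18
Reactants: 36 (4S)-4-benzyl-3-{[(2R,3S,4S)-2-D-4-methyl-5-oxooxolan-3-yl]carbonyl}-1,3-oxazolidin-2-one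
Product: 38 (2R,3S,4S)-2-D-4-methyl-5-oxooxolane-3-carboxylic acid, via peracid 37 (not isolated)
Conditions: LiOH, H2O2, THF/H2O, 0 °C; Na2SO3; then 1 M HCl
Reagents that add atoms: hydrogen peroxide, OO
Why: Hydroperoxide cleaves the exocyclic imide carbonyl selectively (standard auxiliary removal), being too weakly basic to trigger β-elimination of the lactone oxygen.

Step 19
Reactants: 38 (2R,3S,4S)-2-D-4-methyl-5-oxooxolane-3-carboxylic acid; 39 (trimethylsilyl)diazomethane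
Product: 42 (3S,4S,5R)-4-(chloroacetyl)-5-D-3-methyloxolan-2-one, via acid chloride 40 (not isolated), via diazoketone 41 (not isolated)
Conditions: (COCl)2, DMF (cat.), CH2Cl2, 0 °C; then 39, THF/MeCN, 0 °C; then HCl (2 M in Et2O), −20 → 0 °C
Reagents that add atoms: hydrogen chloride, Cl
Why: Acylation of the diazoalkane and HCl cleavage of the diazoketone (Nierenstein-type chloromethyl ketone synthesis) add C9 under base-free conditions, so C7 is neither epimerised nor eliminated.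

Step 20
Reactants: 42 (3S,4S,5R)-4-(chloroacetyl)-5-D-3-methyloxolan-2-one
Product: 43 (3S,4R,5R)-4-[(1R)-2-chloro-1-hydroxyethyl]-5-D-3-methyloxolan-2-one
Conditions: (R)-Me-CBS (20 mol %), catecholborane, PhMe/CH2Cl2, −78 → −40 °C
Reagents that add atoms: none
Why: Corey–Bakshi–Shibata reduction: the (R)-oxazaborolidine binds the ketone with the branched C7 residue as the large group and CH2Cl as the small one and delivers hydride to give the (8R)-chlorohydrin by catalyst control; catecholborane spares the alkenes.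

Step 21
Reactants: 43 (3S,4R,5R)-4-[(1R)-2-chloro-1-hydroxyethyl]-5-D-3-methyloxolan-2-one
Product: 44 (3S,4S,5R)-5-D-3-methyl-4-[(2R)-oxiran-2-yl]oxolan-2-one
Conditions: NaH (1.1 equiv), THF, 0 °C
Reagents that add atoms: none
Why: Intramolecular Williamson (3-exo-tet) closure of the chlorohydrin keeps the C8 configuration because the C8–O bond is not broken.

Step 22
Reactants: 44 (3S,4S,5R)-5-D-3-methyl-4-[(2R)-oxiran-2-yl]oxolan-2-one
Product: 46 (3S,3aR,4S,6Z,10Z,11aR)-10-{[(tert-butyldiphenylsilyl)oxy]methyl}-4-hydroxy-3,6-dimethyl-3a,4,5,8,9,11a-hexahydrocyclodeca[b]furan-2(3H)-one, via iodohydrin 45 (not isolated)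
Conditions: NiBr2·glyme (20 mol %), 4,4′-di-tert-butyl-2,2′-bipyridine (24 mol %), NaI (50 mol %), Et3N·HCl (1.5 equiv), Mn powder (3 equiv), DMPU/THF, 25 °C, syringe-pump addition of 44 over 12 h (final 2 mM)
Reagents that add atoms: none
Why: Proposed new method: intramolecular Ni/iodide co-catalysed reductive cross-electrophile coupling of an alkenyl iodide with a terminal epoxide — iodide opens the oxirane reversibly at C9 to iodohydrin 45, (bipyridine)Ni(0) inserts into the Z-alkenyl C10–I bond with retention, the reduced alkenyl–Ni(I) abstracts iodine from the tethered C9–I and recombines with the primary radical, and reductive elimination from alkenyl(alkyl)Ni(III) forms C9–C10, closing the ten-membered ring and leaving C8–OH with its configuration intact; the closest known reactions are the intermolecular Ni/iodide co-catalysed reductive coupling of terminal epoxides with aryl or vinyl halides and Ni-catalysed alkyl–alkenyl cross-electrophile coupling, neither shown for medium-ring closure; the trans-fused lactone disfavours the competing 5-exo cyclisation of the C9 radical onto C4=C5 (it would give a trans-bicyclo[3.3.0] system).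

Step 23
Reactants: 46 (3S,3aR,4S,6Z,10Z,11aR)-10-{[(tert-butyldiphenylsilyl)oxy]methyl}-4-hydroxy-3,6-dimethyl-3a,4,5,8,9,11a-hexahydrocyclodeca[b]furan-2(3H)-one; 33 (2E)-4-[(tert-butyldimethylsilyl)oxy]-2-methylbut-2-enoic acid
Product: 48 (3S,3aR,4S,6Z,10Z,11aR)-10-{[(tert-butyldiphenylsilyl)oxy]methyl}-3,6-dimethyl-2-oxo-2,3,3a,4,5,8,9,11a-octahydrocyclodeca[b]furan-4-yl (2E)-4-[(tert-butyldimethylsilyl)oxy]-2-methylbut-2-enoate, via mixed Yamaguchi anhydride 47 (not isolated)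
Conditions: 33, 2,4,6-trichlorobenzoyl chloride, Et3N, THF, rt; then 46, DMAP, PhMe, rt
Reagents that add atoms: none
Why: Yamaguchi esterification acylates the hindered secondary C8–OH faster than base-induced 6,12→8,12 translactonisation, and the E-configured tiglate-type acid does not isomerise.

Step 24
Reactants: 48 (3S,3aR,4S,6Z,10Z,11aR)-10-{[(tert-butyldiphenylsilyl)oxy]methyl}-3,6-dimethyl-2-oxo-2,3,3a,4,5,8,9,11a-octahydrocyclodeca[b]furan-4-yl (2E)-4-[(tert-butyldimethylsilyl)oxy]-2-methylbut-2-enoate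
Product: 49 (3S,3aR,4S,6Z,10Z,11aR)-10-(hydroxymethyl)-3,6-dimethyl-2-oxo-2,3,3a,4,5,8,9,11a-octahydrocyclodeca[b]furan-4-yl (2E)-4-hydroxy-2-methylbut-2-enoate
Conditions: HF·pyridine, pyridine/THF, 0 °C → rt
Reagents that add atoms: none
Why: Buffered fluoride desilylation removes both primary silyl ethers without acyl migration or lactone opening.

**Compound list**
1 | prop-2-yn-1-ol | C#CCO | starting material
2 | 2-(2-bromoethyl)-1,3-dioxolane | BrCCC1OCCO1 | starting material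
3 | [2-(1,3-dioxolan-2-yl)ethyl]magnesium bromide (not isolated) | Br[Mg]CCC1OCCO1 | intermediate
4 | (Z)-alkenylmagnesium bromide / bromomagnesium alkoxide chelate, Mg on C5 cis to CH2O (not isolated) | Br[Mg]/C=C(\CO[Mg]Br)CCC1OCCO1 | intermediate
5 | (Z)-2-[2-(1,3-dioxolan-2-yl)ethyl]-3-iodoprop-2-en-1-ol | OC/C(CCC1OCCO1)=C\I | intermediate
6 | tert-butyl{[(2Z)-2-[2-(1,3-dioxolan-2-yl)ethyl]-3-iodoprop-2-en-1-yl]oxy}diphenylsilane | I/C=C(\CO[Si](c1ccccc1)(c1ccccc1)C(C)(C)C)CCC1OCCO1 | intermediate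
7 | carbon monoxide | [C-]#[O+] | starting material
8 | (2Z)-3-{[(tert-butyldiphenylsilyl)oxy]methyl}-5-(1,3-dioxolan-2-yl)-N-methoxy-N-methylpent-2-enamide | CON(C)C(=O)/C=C(\CO[Si](c1ccccc1)(c1ccccc1)C(C)(C)C)CCC1OCCO1 | intermediate
9 | (2Z)-3-{[(tert-butyldiphenylsilyl)oxy]methyl}-N-methoxy-N-methyl-6-oxohex-2-enamide | CON(C)C(=O)/C=C(\CO[Si](c1ccccc1)(c1ccccc1)C(C)(C)C)CCC=O | intermediate
10 | iodoethane | CCI | starting material
11 | ethyltriphenylphosphonium iodide | CC[P+](c1ccccc1)(c1ccccc1)c1ccccc1.[I-] | intermediate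
12 | ethylidenetriphenylphosphorane (not isolated) | CC=P(c1ccccc1)(c1ccccc1)c1ccccc1 | intermediate
13 | (1-iodoethyl)triphenylphosphonium iodide (not isolated) | CC(I)[P+](c1ccccc1)(c1ccccc1)c1ccccc1.[I-] | intermediate
14 | (1-iodoethylidene)triphenylphosphorane (not isolated) | CC(I)=P(c1ccccc1)(c1ccccc1)c1ccccc1 | intermediate
15 | (2Z,6Z)-3-{[(tert-butyldiphenylsilyl)oxy]methyl}-7-iodo-N-methoxy-N-methylocta-2,6-dienamide | CON(C)C(=O)/C=C(\CO[Si](c1ccccc1)(c1ccccc1)C(C)(C)C)CC/C=C(/C)I | intermediate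
16 | (2Z,6Z)-3-{[(tert-butyldiphenylsilyl)oxy]methyl}-7-iodoocta-2,6-dienal | O=C/C=C(\CO[Si](c1ccccc1)(c1ccccc1)C(C)(C)C)CC/C=C(/C)I | intermediate
17 | propanoyl chloride | CCC(Cl)=O | starting material
18 | (4R)-4-benzyl-3-propanoyl-1,3-oxazolidin-2-one | CCC(=O)N1[C@H](Cc2ccccc2)COC1=O | intermediate
19 | 3-iodoprop-1-ene | C=CCI | starting material
20 | sodium (Z)-enolate of 18 (not isolated) | C/C=C(\[O-])N1[C@H](Cc2ccccc2)COC1=O.[Na+] | intermediate
21 | (4R)-4-benzyl-3-[(2S)-2-methylpent-4-enoyl]-1,3-oxazolidin-2-one | C=CC[C@H](C)C(=O)N1[C@H](Cc2ccccc2)COC1=O | intermediate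
22 | methyl (2S)-2-methylpent-4-enoate | C=CC[C@H](C)C(=O)OC | intermediate
23 | (3S)-4-methoxy-3-methyl-4-oxobutanoic acid | OC(=O)C[C@H](C)C(=O)OC | intermediate
24 | mixed anhydride of 23 with pivalic acid (not isolated) | CC(C)(C)C(=O)OC(=O)C[C@H](C)C(=O)OC | intermediate
25 | methyl (2S)-4-[(4S)-4-benzyl-2-oxo-1,3-oxazolidin-3-yl]-2-methyl-4-oxobutanoate | COC(=O)[C@@H](C)CC(=O)N1[C@@H](Cc2ccccc2)COC1=O | intermediate
26 | methyl 2-bromopropanoate | CC(Br)C(=O)OC | starting material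
27 | (1-methoxy-1-oxopropan-2-yl)triphenylphosphonium bromide (not isolated) | COC(=O)C(C)[P+](c1ccccc1)(c1ccccc1)c1ccccc1.[Br-] | intermediate
28 | methyl 2-(triphenyl-λ5-phosphanylidene)propanoate | COC(=O)C(C)=P(c1ccccc1)(c1ccccc1)c1ccccc1 | intermediate
29 | 1,4-dioxane-2,5-diol (glycolaldehyde dimer) | OC1COC(O)CO1 | starting material
30 | 2-hydroxyacetaldehyde (not isolated) | OCC=O | intermediate
31 | methyl (2E)-4-hydroxy-2-methylbut-2-enoate | COC(=O)/C(C)=C/CO | intermediate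
32 | methyl (2E)-4-[(tert-butyldimethylsilyl)oxy]-2-methylbut-2-enoate | COC(=O)/C(C)=C/CO[Si](C)(C)C(C)(C)C | intermediate
33 | (2E)-4-[(tert-butyldimethylsilyl)oxy]-2-methylbut-2-enoic acid | OC(=O)/C(C)=C/CO[Si](C)(C)C(C)(C)C | intermediate
34 | dibutylboron (Z)-enolate of 25 (not isolated) | COC(=O)[C@@H](C)/C=C(\OB(CCCC)CCCC)N1[C@@H](Cc2ccccc2)COC1=O | intermediate
35 | methyl (2S,3S,4R,5Z,9Z)-3-{[(4S)-4-benzyl-2-oxo-1,3-oxazolidin-3-yl]carbonyl}-6-{[(tert-butyldiphenylsilyl)oxy]methyl}-4-hydroxy-10-iodo-2-methylundeca-5,9-dienoate (syn-aldol adduct, not isolated) | C/C(I)=C/CC/C(CO[Si](c1ccccc1)(c1ccccc1)C(C)(C)C)=C/[C@@H](O)[C@H]([C@H](C)C(=O)OC)C(=O)N1[C@@H](Cc2ccccc2)COC1=O | intermediate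
36 | (4S)-4-benzyl-3-{[(2R,3S,4S)-2-D-4-methyl-5-oxooxolan-3-yl]carbonyl}-1,3-oxazolidin-2-one (all-trans lactone; 6R,7S,11S) | C/C(I)=C/CC/C(CO[Si](c1ccccc1)(c1ccccc1)C(C)(C)C)=C/[C@H]1OC(=O)[C@@H](C)[C@@H]1C(=O)N1[C@@H](Cc2ccccc2)COC1=O | intermediate
37 | (2R,3S,4S)-2-D-4-methyl-5-oxooxolane-3-carboperoxoic acid (not isolated) | C/C(I)=C/CC/C(CO[Si](c1ccccc1)(c1ccccc1)C(C)(C)C)=C/[C@H]1OC(=O)[C@@H](C)[C@@H]1C(=O)OO | intermediate
38 | (2R,3S,4S)-2-D-4-methyl-5-oxooxolane-3-carboxylic acid | C/C(I)=C/CC/C(CO[Si](c1ccccc1)(c1ccccc1)C(C)(C)C)=C/[C@H]1OC(=O)[C@@H](C)[C@@H]1C(=O)O | intermediate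
39 | (trimethylsilyl)diazomethane | C[Si](C)(C)C=[N+]=[N-] | starting material
40 | (2R,3S,4S)-2-D-4-methyl-5-oxooxolane-3-carbonyl chloride (not isolated) | C/C(I)=C/CC/C(CO[Si](c1ccccc1)(c1ccccc1)C(C)(C)C)=C/[C@H]1OC(=O)[C@@H](C)[C@@H]1C(Cl)=O | intermediate
41 | (3S,4S,5R)-4-(diazoacetyl)-5-D-3-methyloxolan-2-one (not isolated) | C/C(I)=C/CC/C(CO[Si](c1ccccc1)(c1ccccc1)C(C)(C)C)=C/[C@H]1OC(=O)[C@@H](C)[C@@H]1C(=O)C=[N+]=[N-] | intermediate
42 | (3S,4S,5R)-4-(chloroacetyl)-5-D-3-methyloxolan-2-one | C/C(I)=C/CC/C(CO[Si](c1ccccc1)(c1ccccc1)C(C)(C)C)=C/[C@H]1OC(=O)[C@@H](C)[C@@H]1C(=O)CCl | intermediate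
43 | (3S,4R,5R)-4-[(1R)-2-chloro-1-hydroxyethyl]-5-D-3-methyloxolan-2-one | C/C(I)=C/CC/C(CO[Si](c1ccccc1)(c1ccccc1)C(C)(C)C)=C/[C@H]1OC(=O)[C@@H](C)[C@@H]1[C@@H](O)CCl | intermediate
44 | (3S,4S,5R)-5-D-3-methyl-4-[(2R)-oxiran-2-yl]oxolan-2-one | C/C(I)=C/CC/C(CO[Si](c1ccccc1)(c1ccccc1)C(C)(C)C)=C/[C@H]1OC(=O)[C@@H](C)[C@@H]1[C@@H]1CO1 | intermediate
45 | (3S,4R,5R)-5-D-4-[(1R)-1-hydroxy-2-iodoethyl]-3-methyloxolan-2-one (not isolated) | C/C(I)=C/CC/C(CO[Si](c1ccccc1)(c1ccccc1)C(C)(C)C)=C/[C@H]1OC(=O)[C@@H](C)[C@@H]1[C@@H](O)CI | intermediate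
46 | (3S,3aR,4S,6Z,10Z,11aR)-10-{[(tert-butyldiphenylsilyl)oxy]methyl}-4-hydroxy-3,6-dimethyl-3a,4,5,8,9,11a-hexahydrocyclodeca[b]furan-2(3H)-one | C/C1=C/CC/C(CO[Si](c3ccccc3)(c3ccccc3)C(C)(C)C)=C/[C@H]2OC(=O)[C@@H](C)[C@@H]2[C@@H](O)C1 | intermediate
47 | (2E)-4-[(tert-butyldimethylsilyl)oxy]-2-methylbut-2-enoic 2,4,6-trichlorobenzoic anhydride (not isolated) | O=C(OC(=O)/C(C)=C/CO[Si](C)(C)C(C)(C)C)c1c(Cl)cc(Cl)cc1Cl | intermediate
48 | (3S,3aR,4S,6Z,10Z,11aR)-10-{[(tert-butyldiphenylsilyl)oxy]methyl}-3,6-dimethyl-2-oxo-2,3,3a,4,5,8,9,11a-octahydrocyclodeca[b]furan-4-yl (2E)-4-[(tert-butyldimethylsilyl)oxy]-2-methylbut-2-enoate | C/C1=C/CC/C(CO[Si](c3ccccc3)(c3ccccc3)C(C)(C)C)=C/[C@H]2OC(=O)[C@@H](C)[C@@H]2[C@@H](OC(=O)/C(C)=C/CO[Si](C)(C)C(C)(C)C)C1 | intermediate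
49 | (3S,3aR,4S,6Z,10Z,11aR)-10-(hydroxymethyl)-3,6-dimethyl-2-oxo-2,3,3a,4,5,8,9,11a-octahydrocyclodeca[b]furan-4-yl (2E)-4-hydroxy-2-methylbut-2-enoate (CNP0222998.2) | C/C1=C/CC/C(CO)=C/[C@H]2OC(=O)[C@@H](C)[C@@H]2[C@@H](OC(=O)/C(C)=C/CO)C1 | target

**Totals and risks**

Total step count: 24. Longest linear sequence: 14 (steps 1–4, 6, 7, 17–24).

Steps most likely to fail:

Step 22 (proposed Ni-catalysed reductive macrocyclisation; risks are oligomerisation, protodehalogenation and radical side reactions). The fallback uses known polar chemistry and sets out from epoxide 44. LiI/AcOH in THF opens it to iodohydrin 45, now isolated. TESOTf/2,6-lutidine gives iodohydrin triethylsilyl ether F1. Activated zinc dust with LiCl in THF inserts only into the primary C–I bond to give alkylzinc iodide F2. Syringe-pump addition of this to Pd2(dba)3/SPhos at 60 °C effects an intramolecular alkyl–alkenyl Negishi coupling with retention of the Z-geometry, giving macrocyclic triethylsilyl ether F3. PPTS in MeOH removes the TES group and the route is rejoined at alcohol 46.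

Step 20 (catalyst control at C8 may be eroded by the substrate's own facial bias). The fallback sets out from chloroketone 42. Luche reduction (NaBH4, CeCl3, MeOH, −40 °C) gives chlorohydrin epimer mixture F4. NaH closes both epimers to oxirane epimer mixture F5. A hydrolytic kinetic resolution with the (salen)Co(III)OAc enantiomer that hydrolyses the (8S)-oxirane (0.55 equiv H2O; both catalyst hands to be screened) converts the unwanted epimer into (8S)-diol F6, removed by chromatography. The unreacted (8R)-oxirane is epoxide 44, where the route is rejoined.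

Step 17 (the β-branched, ester-bearing imide may enolise or lactonise poorly). The fallback sets out from enal 16 and uses the unbranched succinate donor, for which the tandem aldol–lactonisation is well precedented. Succinic anhydride is opened with MeOH to monomethyl succinate F7. PivCl/Et3N/LiCl with (S)-4-benzyl-1,3-oxazolidin-2-one converts it into unbranched imide F8. Its dibutylboron enolate and 16 give 11-demethyl lactone imide F9. LiOH/H2O2 gives 11-demethyl lactone acid F10. Dianion methylation (NaHMDS 2.2 equiv, MeI, THF, −78 °C; methyl enters trans to the C7 carboxyl) rejoins the route at acid 38.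

**Further compounds**
F1 | step 22 | (3S,4S,5R)-5-D-4-[(1R)-2-iodo-1-(triethylsilyloxy)ethyl]-3-methyloxolan-2-one | C/C(I)=C/CC/C(CO[Si](c1ccccc1)(c1ccccc1)C(C)(C)C)=C/[C@H]1OC(=O)[C@@H](C)[C@@H]1[C@@H](O[Si](CC)(CC)CC)CI
F2 | step 22 | primary alkylzinc iodide from F1 (C9–ZnI, configuration as F1) | C/C(I)=C/CC/C(CO[Si](c1ccccc1)(c1ccccc1)C(C)(C)C)=C/[C@H]1OC(=O)[C@@H](C)[C@@H]1[C@@H](O[Si](CC)(CC)CC)C[Zn]I
F3 | step 22 | 8-O-triethylsilyl ether of 46 | C/C1=C/CC/C(CO[Si](c3ccccc3)(c3ccccc3)C(C)(C)C)=C/[C@H]2OC(=O)[C@@H](C)[C@@H]2[C@@H](O[Si](CC)(CC)CC)C1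
F4 | step 20 | chlorohydrin 43 as a mixture of C8 epimers | C/C(I)=C/CC/C(CO[Si](c1ccccc1)(c1ccccc1)C(C)(C)C)=C/[C@H]1OC(=O)[C@@H](C)[C@@H]1C(O)CCl
F5 | step 20 | oxirane 44 as a mixture of C8 epimers | C/C(I)=C/CC/C(CO[Si](c1ccccc1)(c1ccccc1)C(C)(C)C)=C/[C@H]1OC(=O)[C@@H](C)[C@@H]1C1CO1
F6 | step 20 | (3S,4R,5R)-5-D-4-[(1S)-1,2-dihydroxyethyl]-3-methyloxolan-2-one (8-epi diol) | C/C(I)=C/CC/C(CO[Si](c1ccccc1)(c1ccccc1)C(C)(C)C)=C/[C@H]1OC(=O)[C@@H](C)[C@@H]1[C@H](O)CO
F7 | step 17 | 4-methoxy-4-oxobutanoic acid | COC(=O)CCC(=O)O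
F8 | step 17 | methyl 4-[(4S)-4-benzyl-2-oxo-1,3-oxazolidin-3-yl]-4-oxobutanoate | COC(=O)CCC(=O)N1[C@@H](Cc2ccccc2)COC1=O
F9 | step 17 | (4S)-4-benzyl-3-{[(2R,3S)-2-D-5-oxooxolan-3-yl]carbonyl}-1,3-oxazolidin-2-one | C/C(I)=C/CC/C(CO[Si](c1ccccc1)(c1ccccc1)C(C)(C)C)=C/[C@H]1OC(=O)C[C@@H]1C(=O)N1[C@@H](Cc2ccccc2)COC1=O
F10 | step 17 | (2R,3S)-2-D-5-oxooxolane-3-carboxylic acid | C/C(I)=C/CC/C(CO[Si](c1ccccc1)(c1ccccc1)C(C)(C)C)=C/[C@H]1OC(=O)C[C@@H]1C(=O)O
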